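**Plan**

1. Ring A (C1' bears the aroyl carbon, C2' the formyl group, C3' the hydroxyl, C6' the prenyl group) is read as a 6-acylsalicylate. The C2' formyl group is traced back to a methyl ester and the ring is cut at C4'–C5' and C1'–C2'.
2. This gives a 1,3-bis(silyloxy)diene from methyl acetoacetate and a 3-(silyloxymethylidene)-1,2-diketone. The diketone is cut between C1' and the aroyl carbon (dithiane acyl anion plus ring B aldehyde) and at C5'–C6' (formyl equivalent).
3. The dioxane ring of ring B is cut at its two O–C(sp3) bonds into a catechol aldehyde and an epoxy tosylate made from 3-methylbut-2-en-1-ol.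
4. Forward: the dioxane ring closes first (step 3), the seven-carbon chain is joined (step 6) and formylated (step 9), ring A closes by cyclocondensation (step 13), then the ester is taken to the aldehyde and both silyl ethers are removed last.
5. The single stereocentre is set by Sharpless asymmetric epoxidation with L-(+)-diethyl tartrate (2S) and inverted once, to 3R, when the phenoxide opens the epoxide; nothing later touches it.

Key step: step 13

Remark 1: Ar stands for the (3R)-3-{2-[(tert-butyldimethylsilyl)oxy]propan-2-yl}-7-methyl-2,3-dihydro-1,4-benzodioxin-5-yl group (ring B with its silylated side chain).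

Remark 2: Enol ether 19 is drawn as the Z isomer silylated on the formyl oxygen; the E isomer or the tautomeric O-silyl isomer is assumed to converge on the same salicylate, because this double bond ends up inside ring A. Compounds 21 and 23 are used as double-bond isomer mixtures, and 14 and 26 as epimer mixtures at a carbinol carbon that is oxidised later.

**Route**

Step 1
Reactants: 1 2-hydroxy-3-methoxy-5-methylbenzaldehyde
Product: 2 2,3-dihydroxy-5-methylbenzaldehyde
Conditions: BBr3, CH2Cl2, −78 → 0 °C; then H2O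
Reagents that add atoms: none
Why: Lewis acid cleavage of an aryl methyl ether, in which boron binds the methoxy oxygen and bromide removes the methyl group by SN2 while the ortho-hydroxy aldehyde is held as a borate chelate.

Step 2
Reactants: 3 3-methylbut-2-en-1-ol
Product: 5 [(2S)-3,3-dimethyloxiran-2-yl]methyl 4-methylbenzenesulfonate, via epoxy alcohol 4 (not isolated)
Conditions: Ti(O-i-Pr)4 (cat.), L-(+)-diethyl tartrate (cat.), t-BuOOH, 4 Å MS, CH2Cl2, −20 °C; then P(OMe)3; then TsCl, Et3N, DMAP (cat.), −10 °C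
Reagents that add atoms: tert-butyl hydroperoxide, CC(C)(C)OO; 4-methylbenzenesulfonyl chloride, Cc1ccc(cc1)S(=O)(=O)Cl
Why: Sharpless asymmetric epoxidation, in which the titanium tartrate complex delivers oxygen to the face that gives the 2S epoxide (reagent control by the L-(+)-tartrate, as for other 3,3-disubstituted allylic alcohols), followed by sulfonylation in the same flask so that the small water-soluble epoxy alcohol need not be isolated.

Step 3
Reactants: 2 2,3-dihydroxy-5-methylbenzaldehyde; 5 [(2S)-3,3-dimethyloxiran-2-yl]methyl 4-methylbenzenesulfonate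
Product: 7 (3R)-3-(2-hydroxypropan-2-yl)-7-methyl-2,3-dihydro-1,4-benzodioxine-5-carbaldehyde, via epoxy ether phenoxide 6 (not isolated)
Conditions: NaH (2.2 equiv), DMSO, 20 °C; then 5; 20 → 60 °C; then H2O
Reagents that add atoms: none
Why: Williamson etherification then intramolecular epoxide opening, in which the phenoxide meta to the formyl group (the more nucleophilic one, since the ortho phenoxide is conjugated and chelated) displaces the primary tosylate without touching C2, and the remaining phenoxide opens the epoxide at its secondary carbon in a 6-exo-tet SN2 reaction with inversion, turning the 2S epoxide into the 3R benzodioxane and leaving the tertiary alcohol.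

Step 4
Reactants: 7 (3R)-3-(2-hydroxypropan-2-yl)-7-methyl-2,3-dihydro-1,4-benzodioxine-5-carbaldehyde
Product: 8 Ar–CHO, (3R)-3-{2-[(tert-butyldimethylsilyl)oxy]propan-2-yl}-7-methyl-2,3-dihydro-1,4-benzodioxine-5-carbaldehyde
Conditions: TBSOTf, 2,6-lutidine, CH2Cl2, 0 °C
Reagents that add atoms: tert-butyldimethylsilyl trifluoromethanesulfonate, CC(C)(C)[Si](C)(C)OS(=O)(=O)C(F)(F)F
Why: Silylation of a tertiary alcohol with a silyl triflate and a hindered pyridine base, which the non-enolisable aldehyde survives.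

Step 5
Reactants: 9 1,3-dithiane; 10 5-bromo-2-methylpent-2-ene
Product: 12 2-(4-methylpent-3-en-1-yl)-1,3-dithiane, via 2-lithio-1,3-dithiane 11 (not isolated)
Conditions: n-BuLi, THF, −30 °C; then 10, −78 → 0 °C
Reagents that add atoms: none
Why: Corey–Seebach alkylation, in which the lithiated dithiane displaces the primary bromide by SN2.

Step 6
Reactants: 12 2-(4-methylpent-3-en-1-yl)-1,3-dithiane; 8 Ar–CHO
Product: 14 Ar[2-(4-methylpent-3-en-1-yl)-1,3-dithian-2-yl]methanol (epimers at the carbinol carbon), via lithiated dithiane 13 (not isolated)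
Conditions: n-BuLi, THF, −30 °C; then 8, −78 °C; then H2O
Reagents that add atoms: none
Why: Corey–Seebach acyl anion addition to a non-enolisable aryl aldehyde, whose new carbinol centre forms unselectively and is removed by oxidation in the next step.

Step 7
Reactants: 14 Ar[2-(4-methylpent-3-en-1-yl)-1,3-dithian-2-yl]methanol
Product: 15 Ar 2-(4-methylpent-3-en-1-yl)-1,3-dithian-2-yl ketone
Conditions: (COCl)2, DMSO, CH2Cl2, −78 °C; then Et3N, −78 → 0 °C
Reagents that add atoms: none
Why: Swern oxidation of a benzylic secondary alcohol, which at −78 °C leaves the thioacetal, the silyl ether and the alkene untouched.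

Step 8
Reactants: 15 Ar 2-(4-methylpent-3-en-1-yl)-1,3-dithian-2-yl ketone
Product: 16 1-Ar-6-methylhept-5-ene-1,2-dione
Conditions: MeI, CaCO3, MeCN/H2O (9:1), 45 °C
Reagents that add atoms: water, O
Why: Alkylative hydrolysis of the dithiane, in which S-methylation turns sulfur into a leaving group and water supplies the carbonyl oxygen, chosen because MeI does not attack the trisubstituted alkene as halonium or mercury reagents would.

Step 9
Reactants: 16 1-Ar-6-methylhept-5-ene-1,2-dione
Product: 18 (3Z)-1-Ar-3-(hydroxymethylidene)-6-methylhept-5-ene-1,2-dione, via enaminone 17 (not isolated)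
Conditions: t-BuOCH(NMe2)2, toluene, 80 °C; then 1 M aq HCl, THF, 20 °C
Reagents that add atoms: tert-butoxybis(dimethylamino)methane, CN(C)C(OC(C)(C)C)N(C)C; water, O
Why: Aminomethylenation of the only enolisable position (the C3 methylene) with an aminal ester gives the vinylogous amide, and acid hydrolysis releases the chelated hydroxymethylidene ketone, a formylation that avoids the strong base a Claisen condensation would bring to the 1,2-diketone.

Step 10
Reactants: 18 (3Z)-1-Ar-3-(hydroxymethylidene)-6-methylhept-5-ene-1,2-dione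
Product: 19 (3Z)-1-Ar-6-methyl-3-{[(trimethylsilyl)oxy]methylidene}hept-5-ene-1,2-dione
Conditions: Me3SiCl, Et3N, toluene, 20 °C
Reagents that add atoms: chlorotrimethylsilane, C[Si](C)(C)Cl
Why: O-Silylation of the enolised β-keto aldehyde gives the 3-silyloxy-2-en-1-one, which is used without chromatography because it is moisture-sensitive.

Step 11
Reactants: 20 methyl acetoacetate
Product: 21 methyl 3-[(trimethylsilyl)oxy]but-2-enoate
Conditions: Me3SiCl, Et3N, pentane, 20 °C
Reagents that add atoms: chlorotrimethylsilane, C[Si](C)(C)Cl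
Why: Silyl enol ether formation from the enolised β-keto ester by soft enolisation with amine base and silyl chloride.

Step 12
Reactants: 21 methyl 3-[(trimethylsilyl)oxy]but-2-enoate
Product: 23 1-methoxy-1,3-bis[(trimethylsilyl)oxy]buta-1,3-diene, via lithium dienolate 22 (not isolated)
Conditions: LiN(i-Pr)2, THF, −78 °C; then Me3SiCl, −78 → 20 °C
Reagents that add atoms: chlorotrimethylsilane, C[Si](C)(C)Cl
Why: Kinetic γ-deprotonation of the vinylogous ester by the lithium amide and O-silylation of the dienolate give the 1,3-bis(silyloxy)diene.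

Step 13
Reactants: 19 (3Z)-1-Ar-6-methyl-3-{[(trimethylsilyl)oxy]methylidene}hept-5-ene-1,2-dione; 23 1-methoxy-1,3-bis[(trimethylsilyl)oxy]buta-1,3-diene
Product: 24 methyl 2-(Ar-carbonyl)-6-hydroxy-3-(3-methylbut-2-en-1-yl)benzoate
Conditions: 23 (1.5 equiv), TiCl4 (1.1 equiv), 4 Å MS, CH2Cl2, −78 → 20 °C; then H2O
Reagents that add atoms: none
Why: TiCl4 activates the silyloxymethylidene enone of 19 as a vinylogous silyl ester, and the unsubstituted terminal carbon of diene 23 adds to the CH–OSi carbon in a Mukaiyama–Michael step (C4'–C5'), after which loss of silanolate restores an enone. The titanium enolate of the resulting β-keto ester then attacks the neighbouring inner ketone through its central carbon in an intramolecular aldol reaction (C1'–C2'), a 6-exo-trig closure that forms ring A, and dehydration with enolisation aromatises it to the salicylate. The closest known reaction type is the TiCl4-mediated formal [3+3] cyclocondensation of 1,3-bis(silyloxy)-1,3-dienes with 3-silyloxy-2-en-1-ones. No stereocentre is formed, and the ether stereocentre of ring B is remote, not enolisable and untouched. The step needs regioselectivity (terminal diene carbon to the formyl-derived carbon, central carbon to the inner ketone) and chemoselectivity against the aryl ketone: the first should follow from the higher reactivity of the unsubstituted diene terminus toward the unhindered CH terminus, the second from the six-membered closure (attack on the aryl ketone would need a seven-membered ring) and from the shielding and conjugative deactivation of the aryl ketone by its ortho-oxygenated ring.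

Step 14
Reactants: 24 methyl 2-(Ar-carbonyl)-6-hydroxy-3-(3-methylbut-2-en-1-yl)benzoate
Product: 25 methyl 2-(Ar-carbonyl)-6-[(tert-butyldimethylsilyl)oxy]-3-(3-methylbut-2-en-1-yl)benzoate
Conditions: TBSOTf, 2,6-lutidine, CH2Cl2, 0 °C
Reagents that add atoms: tert-butyldimethylsilyl trifluoromethanesulfonate, CC(C)(C)[Si](C)(C)OS(=O)(=O)C(F)(F)F
Why: Silylation of the hydrogen-bonded salicylate phenol with a silyl triflate, needed so that the later activated-DMSO oxidation cannot attack a free phenol.

Step 15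
Reactants: 25 methyl 2-(Ar-carbonyl)-6-[(tert-butyldimethylsilyl)oxy]-3-(3-methylbut-2-en-1-yl)benzoate
Product: 26 {2-[(tert-butyldimethylsilyl)oxy]-6-[Ar(hydroxy)methyl]-5-(3-methylbut-2-en-1-yl)phenyl}methanol (epimers at the benzhydrol carbon)
Conditions: i-Bu2AlH (5 equiv), CH2Cl2, −78 → 0 °C
Reagents that add atoms: none
Why: Aluminium hydride reduction of the ester and the diaryl ketone (any lactol or phthalide stage is reduced further at 0 °C) gives the diol, with a non-basic hydride chosen to limit migration of the aryl silyl group; the benzhydrol centre forms unselectively and is oxidised in the next step.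

Step 16
Reactants: 26 {2-[(tert-butyldimethylsilyl)oxy]-6-[Ar(hydroxy)methyl]-5-(3-methylbut-2-en-1-yl)phenyl}methanol
Product: 27 2-(Ar-carbonyl)-6-[(tert-butyldimethylsilyl)oxy]-3-(3-methylbut-2-en-1-yl)benzaldehyde
Conditions: (COCl)2, DMSO, CH2Cl2, −78 °C; then Et3N, −78 → 0 °C
Reagents that add atoms: none
Why: Swern oxidation, chosen because both alcohols are converted into alkoxysulfonium salts before base is added, so aldehyde and ketone appear together and the hydroxy aldehyde that would close to a lactol and be oxidised to a phthalide is never present.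

Step 17
Reactants: 27 2-(Ar-carbonyl)-6-[(tert-butyldimethylsilyl)oxy]-3-(3-methylbut-2-en-1-yl)benzaldehyde
Product: 28 6-hydroxy-2-{[(3R)-3-(2-hydroxypropan-2-yl)-7-methyl-2,3-dihydro-1,4-benzodioxin-5-yl]carbonyl}-3-(3-methylbut-2-en-1-yl)benzaldehyde (target)
Conditions: HF·pyridine, pyridine, THF, 0 → 20 °C
Reagents that add atoms: none
Why: Fluoride-mediated desilylation under mildly acidic conditions cleaves the aryl and the tertiary silyl ether without exposing the ortho-aroyl benzaldehyde to hydroxide or alkoxide, which could trigger a Cannizzaro–Tishchenko shift to a phthalide.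

**Compound list**

1 | 2-hydroxy-3-methoxy-5-methylbenzaldehyde | COc1cc(C)cc(C=O)c1O | starting material
2 | 2,3-dihydroxy-5-methylbenzaldehyde | O=Cc1cc(C)cc(O)c1O | intermediate
3 | 3-methylbut-2-en-1-ol | CC(C)=CCO | starting material
4 | [(2S)-3,3-dimethyloxiran-2-yl]methanol | OC[C@@H]1OC1(C)C | intermediate
5 | [(2S)-3,3-dimethyloxiran-2-yl]methyl 4-methylbenzenesulfonate | Cc1ccc(cc1)S(=O)(=O)OC[C@@H]1OC1(C)C | intermediate
6 | sodium 2-{[(2S)-3,3-dimethyloxiran-2-yl]methoxy}-6-formyl-4-methylphenolate | O=Cc1cc(C)cc(OC[C@@H]2OC2(C)C)c1[O-].[Na+] | intermediate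
7 | (3R)-3-(2-hydroxypropan-2-yl)-7-methyl-2,3-dihydro-1,4-benzodioxine-5-carbaldehyde | O=Cc1cc(C)cc2c1O[C@@H](C(C)(C)O)CO2 | intermediate
8 | Ar–CHO, (3R)-3-{2-[(tert-butyldimethylsilyl)oxy]propan-2-yl}-7-methyl-2,3-dihydro-1,4-benzodioxine-5-carbaldehyde | O=Cc1cc(C)cc2c1O[C@@H](C(C)(C)O[Si](C)(C)C(C)(C)C)CO2 | intermediate
9 | 1,3-dithiane | C1CSCSC1 | starting material
10 | 5-bromo-2-methylpent-2-ene | CC(C)=CCCBr | starting material
11 | 2-lithio-1,3-dithiane | [Li]C1SCCCS1 | intermediate
12 | 2-(4-methylpent-3-en-1-yl)-1,3-dithiane | CC(C)=CCCC1SCCCS1 | intermediate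
13 | 2-lithio-2-(4-methylpent-3-en-1-yl)-1,3-dithiane | [Li]C1(CCC=C(C)C)SCCCS1 | intermediate
14 | Ar[2-(4-methylpent-3-en-1-yl)-1,3-dithian-2-yl]methanol, epimers at the carbinol carbon | CC(C)=CCCC1(SCCCS1)C(O)c1cc(C)cc2c1O[C@@H](C(C)(C)O[Si](C)(C)C(C)(C)C)CO2 | intermediate
15 | Ar 2-(4-methylpent-3-en-1-yl)-1,3-dithian-2-yl ketone | CC(C)=CCCC1(SCCCS1)C(=O)c1cc(C)cc2c1O[C@@H](C(C)(C)O[Si](C)(C)C(C)(C)C)CO2 | intermediate
16 | 1-Ar-6-methylhept-5-ene-1,2-dione | CC(C)=CCCC(=O)C(=O)c1cc(C)cc2c1O[C@@H](C(C)(C)O[Si](C)(C)C(C)(C)C)CO2 | intermediate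
17 | (3E)-1-Ar-3-[(dimethylamino)methylidene]-6-methylhept-5-ene-1,2-dione | O=C(c1cc(C)cc2c1O[C@@H](C(C)(C)O[Si](C)(C)C(C)(C)C)CO2)C(=O)/C(CC=C(C)C)=C/N(C)C | intermediate
18 | (3Z)-1-Ar-3-(hydroxymethylidene)-6-methylhept-5-ene-1,2-dione | O=C(c1cc(C)cc2c1O[C@@H](C(C)(C)O[Si](C)(C)C(C)(C)C)CO2)C(=O)/C(CC=C(C)C)=C\O | intermediate
19 | (3Z)-1-Ar-6-methyl-3-{[(trimethylsilyl)oxy]methylidene}hept-5-ene-1,2-dione | O=C(c1cc(C)cc2c1O[C@@H](C(C)(C)O[Si](C)(C)C(C)(C)C)CO2)C(=O)/C(CC=C(C)C)=C\O[Si](C)(C)C | intermediate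
20 | methyl acetoacetate | CC(=O)CC(=O)OC | starting material
21 | methyl 3-[(trimethylsilyl)oxy]but-2-enoate, double-bond isomer mixture | COC(=O)C=C(C)O[Si](C)(C)C | intermediate
22 | lithium 1-methoxy-3-[(trimethylsilyl)oxy]buta-1,3-dien-1-olate | COC([O-])=CC(=C)O[Si](C)(C)C.[Li+] | intermediate
23 | 1-methoxy-1,3-bis[(trimethylsilyl)oxy]buta-1,3-diene, double-bond isomer mixture | COC(O[Si](C)(C)C)=CC(=C)O[Si](C)(C)C | intermediate
24 | methyl 2-(Ar-carbonyl)-6-hydroxy-3-(3-methylbut-2-en-1-yl)benzoate | COC(=O)c1c(O)ccc(CC=C(C)C)c1C(=O)c1cc(C)cc2c1O[C@@H](C(C)(C)O[Si](C)(C)C(C)(C)C)CO2 | intermediate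
25 | methyl 2-(Ar-carbonyl)-6-[(tert-butyldimethylsilyl)oxy]-3-(3-methylbut-2-en-1-yl)benzoate | COC(=O)c1c(O[Si](C)(C)C(C)(C)C)ccc(CC=C(C)C)c1C(=O)c1cc(C)cc2c1O[C@@H](C(C)(C)O[Si](C)(C)C(C)(C)C)CO2 | intermediate
26 | {2-[(tert-butyldimethylsilyl)oxy]-6-[Ar(hydroxy)methyl]-5-(3-methylbut-2-en-1-yl)phenyl}methanol, epimers at the benzhydrol carbon | OCc1c(O[Si](C)(C)C(C)(C)C)ccc(CC=C(C)C)c1C(O)c1cc(C)cc2c1O[C@@H](C(C)(C)O[Si](C)(C)C(C)(C)C)CO2 | intermediate
27 | 2-(Ar-carbonyl)-6-[(tert-butyldimethylsilyl)oxy]-3-(3-methylbut-2-en-1-yl)benzaldehyde | O=Cc1c(O[Si](C)(C)C(C)(C)C)ccc(CC=C(C)C)c1C(=O)c1cc(C)cc2c1O[C@@H](C(C)(C)O[Si](C)(C)C(C)(C)C)CO2 | intermediate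
28 | 6-hydroxy-2-{[(3R)-3-(2-hydroxypropan-2-yl)-7-methyl-2,3-dihydro-1,4-benzodioxin-5-yl]carbonyl}-3-(3-methylbut-2-en-1-yl)benzaldehyde | CC(C)=CCc1ccc(O)c(C=O)c1C(=O)c1cc(C)cc2c1O[C@@H](C(C)(C)O)CO2 | target

**Step count**

Total: 17 steps. Longest linear sequence: 13 steps (steps 1, 3, 4, 6, 7, 8, 9, 10, 13, 14, 15, 16, 17).

**Steps most likely to fail and fallbacks**

Step 13 (key step). The diene may add to the titanium-chelated 1,2-diketone instead of the silyloxymethylidene terminus, which would lead to five-membered closure. The Lewis acid may also strip the tertiary silyl ether or add HCl to the prenyl alkene before aromatisation is complete. The fallback sets out from aldehyde 8 and comes back at salicylate 24; it builds ring A by a furan Diels–Alder reaction and ring-opening aromatisation instead of a cyclocondensation. 2-(3-Methylbut-2-en-1-yl)furan F1 would be made from 2-lithiofuran and 1-bromo-3-methylbut-2-ene. Aldehyde 8 would be treated with lithiated methyl propiolate (LiN(SiMe3)2, THF, −78 °C) to give the propargylic alcohol methyl 4-Ar-4-hydroxybut-2-ynoate F2, which MnO2 in CH2Cl2 should oxidise to the ynone methyl 4-Ar-4-oxobut-2-ynoate F3. Warming F3 with F1 in toluene should give the 7-oxanorbornadiene methyl 3-(Ar-carbonyl)-4-(3-methylbut-2-en-1-yl)-7-oxabicyclo[2.2.1]hepta-2,5-diene-2-carboxylate F4; the unsubstituted furan α-carbon should bond to the alkyne carbon β to the ketone, which is the ester-bearing one. BF3·OEt2 in CH2Cl2 at low temperature should then open the oxygen bridge at the prenyl-bearing bridgehead (the better stabilised cation), and hydride shift with enolisation should give 24, with the hydroxyl para to the prenyl group as required.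

Step 9. The enolisable 1,2-diketone may self-condense, or the liberated dimethylamine may add to it, faster than the C3 methylene is aminomethylenated. The fallback sets out from aldehyde 8 and comes back at 18; it masks the aryl carbonyl instead of the inner one, so that formylation is done on a simple ketone with one enolisable side. Aldehyde 8 with propane-1,3-dithiol and catalytic BF3·OEt2 should give 2-Ar-1,3-dithiane F5. Lithiation (n-BuLi, THF) and addition to 5-methylhex-4-enal should give the carbinol 1-(2-Ar-1,3-dithian-2-yl)-5-methylhex-4-en-1-ol F6, and Swern oxidation the ketone 1-(2-Ar-1,3-dithian-2-yl)-5-methylhex-4-en-1-one F7. Claisen formylation (HCO2Et, NaH, THF) should give (2Z)-1-(2-Ar-1,3-dithian-2-yl)-2-(hydroxymethylidene)-5-methylhex-4-en-1-one F8, and alkylative dithiane hydrolysis (MeI, CaCO3, aqueous MeCN) should release 18.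

Step 16. The hindered benzhydrol may be activated more slowly than the primary alcohol, so that the hydroxy aldehyde closes to a lactol and is over-oxidised, or the benzhydryl alkoxysulfonium ion may ionise and be trapped by the neighbouring hydroxyl as a cyclic ether. The fallback sets out from diol 26 and comes back at 27; it oxidises the two carbinols one after the other with the primary one masked. Selective silylation (Et3SiCl, imidazole, CH2Cl2, −20 °C) should give the primary triethylsilyl ether Ar{3-[(tert-butyldimethylsilyl)oxy]-6-(3-methylbut-2-en-1-yl)-2-{[(triethylsilyl)oxy]methyl}phenyl}methanol F9. Dess–Martin oxidation of the benzhydrol should give the ketone F10, and PPTS in MeOH at 0 °C should remove only the primary silyl ether to give the hydroxy ketone Ar{3-[(tert-butyldimethylsilyl)oxy]-2-(hydroxymethyl)-6-(3-methylbut-2-en-1-yl)phenyl}methanone F11, which may rest as its cyclic hemiketal. A second Dess–Martin oxidation (NaHCO3 buffer) should give 27, since the hemiketal carbon carries no hydrogen and cannot be over-oxidised.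

Further compounds
F1 | step 13 | 2-(3-methylbut-2-en-1-yl)furan | CC(C)=CCc1ccco1
F2 | step 13 | methyl 4-Ar-4-hydroxybut-2-ynoate | COC(=O)C#CC(O)c1cc(C)cc2c1O[C@@H](C(C)(C)O[Si](C)(C)C(C)(C)C)CO2
F3 | step 13 | methyl 4-Ar-4-oxobut-2-ynoate | COC(=O)C#CC(=O)c1cc(C)cc2c1O[C@@H](C(C)(C)O[Si](C)(C)C(C)(C)C)CO2
F4 | step 13 | methyl 3-(Ar-carbonyl)-4-(3-methylbut-2-en-1-yl)-7-oxabicyclo[2.2.1]hepta-2,5-diene-2-carboxylate, bridgehead diastereomer mixture | COC(=O)C1=C(C(=O)c3cc(C)cc4c3O[C@@H](C(C)(C)O[Si](C)(C)C(C)(C)C)CO4)C2(CC=C(C)C)C=CC1O2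
F5 | step 9 | 2-Ar-1,3-dithiane | C1CSC(SC1)c1cc(C)cc2c1O[C@@H](C(C)(C)O[Si](C)(C)C(C)(C)C)CO2
F6 | step 9 | 1-(2-Ar-1,3-dithian-2-yl)-5-methylhex-4-en-1-ol, epimers at the carbinol carbon | CC(C)=CCCC(O)C1(SCCCS1)c1cc(C)cc2c1O[C@@H](C(C)(C)O[Si](C)(C)C(C)(C)C)CO2
F7 | step 9 | 1-(2-Ar-1,3-dithian-2-yl)-5-methylhex-4-en-1-one | CC(C)=CCCC(=O)C1(SCCCS1)c1cc(C)cc2c1O[C@@H](C(C)(C)O[Si](C)(C)C(C)(C)C)CO2
F8 | step 9 | (2Z)-1-(2-Ar-1,3-dithian-2-yl)-2-(hydroxymethylidene)-5-methylhex-4-en-1-one | O/C=C(/CC=C(C)C)C(=O)C1(SCCCS1)c1cc(C)cc2c1O[C@@H](C(C)(C)O[Si](C)(C)C(C)(C)C)CO2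
F9 | step 16 | Ar{3-[(tert-butyldimethylsilyl)oxy]-6-(3-methylbut-2-en-1-yl)-2-{[(triethylsilyl)oxy]methyl}phenyl}methanol, epimers at the benzhydrol carbon | CC[Si](CC)(CC)OCc1c(O[Si](C)(C)C(C)(C)C)ccc(CC=C(C)C)c1C(O)c1cc(C)cc2c1O[C@@H](C(C)(C)O[Si](C)(C)C(C)(C)C)CO2
F10 | step 16 | Ar{3-[(tert-butyldimethylsilyl)oxy]-6-(3-methylbut-2-en-1-yl)-2-{[(triethylsilyl)oxy]methyl}phenyl}methanone | CC[Si](CC)(CC)OCc1c(O[Si](C)(C)C(C)(C)C)ccc(CC=C(C)C)c1C(=O)c1cc(C)cc2c1O[C@@H](C(C)(C)O[Si](C)(C)C(C)(C)C)CO2
F11 | step 16 | Ar{3-[(tert-butyldimethylsilyl)oxy]-2-(hydroxymethyl)-6-(3-methylbut-2-en-1-yl)phenyl}methanone | OCc1c(O[Si](C)(C)C(C)(C)C)ccc(CC=C(C)C)c1C(=O)c1cc(C)cc2c1O[C@@H](C(C)(C)O[Si](C)(C)C(C)(C)C)CO2
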